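**Retrosynthetic overview**
1. The ten-membered ring is closed last by ring-closing metathesis of two vinyl groups (C3=C4, Z) on a seco-triene that already carries all nine stereocentres.
2. C6–C7, the chlorine and the C5 exo-methylene come from one chromium-mediated γ-chloroallylation (new) of a C7 α-hydroxy aldehyde; the lactone is then moved from O9 to O7.
3. C8–OH and C17–H come from epoxidation and SmI2 reduction of a butenolide lactonised on O9, itself made by Ni/Cr coupling at a C9 aldehyde (C8–C9 bond).
4. Ring A is made first by a metal-free oxazaborolidinium Diels–Alder reaction of an achiral acetoxydiene with an achiral enal (C1, C10, C14), followed by reagent-controlled vinylation (C2) and allylic oxidation/methylenation (C11).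
5. Ring order: ring A, then a temporary five-membered isolactone, then the γ-lactone on O7, then the ten-membered ring.

Assumption and convention: the diene, the enal, methyl propionate, methyl dimethoxyacetate and propargyl alcohol are bought; locants are briarane locants (C1 quaternary carbon, C14 ring CH–OAc, C10 ring CH, C19 lactone carbonyl) and β is the face of the C1 methyl group; the target is read as 1R,2S,3Z,6S,7R,8R,9S,10S,14S,17R.

**Route**

Step 1
Reactants: 1 (E)-buta-1,3-dien-1-yl acetate; 2 (E)-4-acetoxy-2-methylbut-2-enal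
Product: 3 ring A aldehyde, (1R,2S,6S)-2-acetoxy-6-(acetoxymethyl)-1-methylcyclohex-3-ene-1-carbaldehyde
Conditions: (R)-o-tolyl oxazaborolidine from diphenylprolinol (20 mol %), Tf2NH (18 mol %), CH2Cl2, −78 to −40 °C
Reagents that add atoms: none
Why: Metal-free oxazaborolidinium-catalysed Diels–Alder reaction in which the boron-bound α-methyl enal reacts ortho and endo (14-OAc cis to CHO), the E-dienophile keeps CH2OAc trans to CHO, and the aryl-shielded catalyst fixes the absolute sense at C1, C10 and C14 (the antipodal catalyst is taken if the facial sense proves opposite).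

Step 2
Reactants: 3 ring A aldehyde
Product: 4 (2S)-vinyl carbinol (CHO of 3 converted into (S)-CH(OH)CH=CH2)
Conditions: Zn(CH=CH2)2 (2 equiv), (−)-3-exo-(dimethylamino)isoborneol (10 mol %), toluene, 0 °C
Reagents that add atoms: divinylzinc Zn(CH=CH2)2, C=C[Zn]C=C
Why: Amino-alcohol-catalysed alkenylzinc 1,2-addition (Oppolzer–Noyori type) in which the ligand delivers vinyl to the si face of the neopentyl aldehyde, giving the (2S)-carbinol under reagent control with the acetates untouched.

Step 3
Reactants: 4 (2S)-vinyl carbinol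
Product: 5 triacetate (2-O-acetyl 4)
Conditions: Ac2O, DMAP, pyridine, CH2Cl2, rt
Reagents that add atoms: acetic anhydride, CC(=O)OC(C)=O
Why: DMAP-catalysed acyl transfer onto the hindered secondary allylic alcohol, with no stereocentre touched.

Step 4
Reactants: 5 triacetate
Product: 6 enone (C11 ketone conjugated to C12=C13)
Conditions: CrO3, 3,5-dimethylpyrazole, CH2Cl2, −20 °C
Reagents that add atoms: chromium trioxide CrO3, O=[Cr](=O)=O
Why: Chromium-based allylic C–H oxidation at C11, the only unhindered allylic CH2 (the C14 and C2 allylic hydrogens are deactivated by their acetoxy groups), with no stereocentre touched.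

Step 5
Reactants: 6 enone
Product: 7 ketone (12,13-dihydro 6)
Conditions: [(Ph3P)CuH]6 (0.4 equiv), H2O, benzene, rt
Reagents that add atoms: none
Why: Conjugate hydride reduction by the copper hydride hexamer is chemoselective for the enone over the terminal vinyl group and the acetates, and C10 keeps its equatorial CH2OAc.

Step 6
Reactants: 7 ketone
Product: 8 exo-methylene triacetate (C11=CH2)
Conditions: Zn, CH2Br2, TiCl4, THF/CH2Cl2, 0 °C to rt
Reagents that add atoms: dibromomethane, BrCBr
Why: Takai–Lombardo methylenation is a non-basic zinc–titanium methylene transfer selective for ketones over esters, so the β-acetoxy ketone neither eliminates nor epimerises at C10.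

Step 7
Reactants: 8 exo-methylene triacetate
Product: 9 primary alcohol (free C9–OH)
Conditions: K2CO3 (0.2 equiv), MeOH, −10 °C
Reagents that add atoms: none
Why: Base-catalysed transesterification removes the unhindered primary acetate much faster than the two neopentyl-type secondary acetates.

Step 8
Reactants: 9 primary alcohol
Product: 10 C9 aldehyde
Conditions: Dess–Martin periodinane, NaHCO3, CH2Cl2, 0 °C
Reagents that add atoms: none
Why: Buffered Dess–Martin oxidation gives the β,γ-unsaturated aldehyde without epimerising C10 or moving the C11 methylene.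

Step 9
Reactants: 11 methyl propionate; 12 methyl dimethoxyacetate
Product: 13 methyl 4,4-dimethoxy-2-methyl-3-oxobutanoate
Conditions: LiN(i-Pr)2 (2.1 equiv), THF, −78 °C; add 12; aq. HCl work-up
Reagents that add atoms: none
Why: Crossed Claisen condensation of the propionate lithium enolate with the non-enolisable dimethoxyacetate, driven forward by the product enolate.

Step 10
Reactants: 13 methyl 4,4-dimethoxy-2-methyl-3-oxobutanoate
Product: 14 methyl (Z)-4,4-dimethoxy-2-methyl-3-(trifluoromethylsulfonyloxy)but-2-enoate
Conditions: NaH, PhNTf2, THF, 0 °C to rt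
Reagents that add atoms: N-phenylbis(trifluoromethanesulfonimide), O=S(=O)(N(c1ccccc1)S(=O)(=O)C(F)(F)F)C(F)(F)F
Why: O-Triflation of the chelated sodium enolate of the β-keto ester gives the (Z)-enol triflate with OTf cis to CO2Me.

Step 11
Reactants: 10 C9 aldehyde; 14 (Z)-enol triflate
Product: 16 (9S)-isobutenolide, via hydroxy ester 15 (not isolated)
Conditions: CrCl2 (3 equiv), NiCl2 (2 mol %), chiral oxazoline–sulfonamide ligand (Kishi type), Et3N, THF, rt
Reagents that add atoms: none
Why: Nozaki–Hiyama–Kishi Ni/Cr coupling with retention of alkene geometry, in which the chiral sulfonamide–chromium complex and attack anti to quaternary C1 give the (9S) carbinol, whose alkoxide lactonises onto the cis ester (O9–C19 isolactone).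

Step 12
Reactants: 16 (9S)-isobutenolide
Product: 17 8,17-epoxy isolactone (epoxide oxygen trans to ring A)
Conditions: aq. NaOCl, pyridine, 0 °C
Reagents that add atoms: sodium hypochlorite NaOCl, [Na+].[O-]Cl
Why: Nucleophilic (Weitz–Scheffer type) epoxidation of the electron-poor butenolide, with hypochlorite adding to C8 on the face trans to the ring A substituent at C9, which sets C8; the C11 methylene and the vinyl group are not electrophilic and stay intact.

Step 13
Reactants: 17 8,17-epoxy isolactone
Product: 18 8-hydroxy isolactone acetal (8-OH trans to ring A, 17-Me cis to C7)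
Conditions: SmI2 (2.5 equiv), THF/MeOH, −90 °C
Reagents that add atoms: none
Why: Samarium diiodide reduction of the α,β-epoxy lactone cleaves the C17–O bond and keeps the C8–O bond, and the samarium enolate is protonated from the alkoxide face (away from ring A and the acetal), giving the target C17 configuration.

Step 14
Reactants: 18 8-hydroxy isolactone acetal
Product: 19 alpha-hydroxy aldehyde (C7 aldehyde)
Conditions: LiBF4, MeCN/H2O (98:2), 60 °C
Reagents that add atoms: water, O
Why: Mild Lewis-acid-promoted acetal hydrolysis unmasks the non-enolisable α-hydroxy aldehyde without touching a stereocentre.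

Step 15
Reactants: 20 prop-2-yn-1-ol
Product: 21 (Z)-2-(chloromethylidene)but-3-en-1-ol
Conditions: CH2=CHMgCl (2.5 equiv), THF/toluene, reflux; then N-chlorosuccinimide, −30 °C
Reagents that add atoms: vinylmagnesium chloride CH2=CHMgCl, C=C[Mg]Cl; N-chlorosuccinimide, O=C1CCC(=O)N1Cl
Why: Anti-carbomagnesiation of the propargylic alkoxide gives a five-membered magnesacycle (vinyl on the internal carbon), and chlorination of the vinyl–magnesium bond with retention gives the Z-chloride.

Step 16
Reactants: 21 (Z)-2-(chloromethylidene)but-3-en-1-ol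
Product: 22 (Z)-2-(bromomethyl)-1-chlorobuta-1,3-diene
Conditions: CBr4, PPh3, CH2Cl2, 0 °C
Reagents that add atoms: carbon tetrabromide, BrC(Br)(Br)Br
Why: Appel bromination of the primary allylic alcohol without allylic shift; the bromide is used at once.

Step 17
Reactants: 19 alpha-hydroxy aldehyde; 22 (Z)-2-(bromomethyl)-1-chlorobuta-1,3-diene
Product: 24 9-hydroxy seco-triene lactone, via isolactone chlorohydrin 23 (not isolated)
Conditions: CrCl2 (2.2 equiv), THF/DMF, 0 °C; aq. NH4Cl; then camphorsulfonic acid (10 mol %), CH2Cl2, rt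
Reagents that add atoms: none
Why: Proposed new method: chromium-mediated γ-chloroallylation of an α-hydroxy aldehyde with a 2-vinyl-3-chloroallyl bromide, in which CrCl2 reduces only the allylic C–Br bond (the vinylic C–Cl bond is inert without nickel) to an allylchromium species that equilibrates to the E form (Cl trans to CH2Cr) and attacks through its chlorine-bearing γ-carbon in a chair six-membered transition state, so C6–C7 forms anti (6S,7R) with the double bond moved to C5=C16, while the aldehyde face follows a non-chelated Felkin–Anh/Cornforth arrangement (attack anti to the C8–O bond, past the smaller C17 arm); acid then moves the lactone from O9 to O7 because this relieves the all-cis isolactone (ring A, C7 chain and 17-Me on one face); the closest known reactions are the anti-selective Nozaki–Hiyama crotylation with CrCl2 and the γ-chloroallylboration of aldehydes to chlorohydrins.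

Step 18
Reactants: 24 9-hydroxy seco-triene lactone
Product: 25 seco-triene triacetate (9-O-acetyl 24)
Conditions: Ac2O, DMAP, pyridine, CH2Cl2, 0 °C to rt
Reagents that add atoms: acetic anhydride, CC(=O)OC(C)=O
Why: DMAP-catalysed acetylation of the secondary 9-OH, while the tertiary 8-OH is too hindered to react and stays free as in the target.

Step 19
Reactants: 25 seco-triene triacetate
Product: 26 CNP0178742.1
Conditions: second-generation Grubbs catalyst (10 mol %), toluene (1 mM), 80 °C
Reagents that add atoms: none
Why: Ring-closing olefin metathesis between the two monosubstituted vinyl groups (the 1,1-disubstituted C11 and C5 methylenes are spectators), with the ten-membered ring accommodating only the (3Z)-alkene.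

**Compound list**
1 | (E)-buta-1,3-dien-1-yl acetate | C=C/C=C/OC(C)=O | starting material
2 | (E)-4-acetoxy-2-methylbut-2-enal | CC(=O)OC/C=C(\C)C=O | starting material
3 | ring A aldehyde, (1R,2S,6S)-2-acetoxy-6-(acetoxymethyl)-1-methylcyclohex-3-ene-1-carbaldehyde (14-OAc cis to CHO, CH2OAc trans to CHO) | C1C=C[C@H](OC(C)=O)[C@](C)(C=O)[C@H]1COC(C)=O | intermediate
4 | (2S)-vinyl carbinol: CHO of 3 converted into (S)-CH(OH)CH=CH2, ring centres as in 3 | C1C=C[C@H](OC(C)=O)[C@](C)([C@@H](O)C=C)[C@H]1COC(C)=O | intermediate
5 | triacetate: 2-O-acetyl 4 (2S; 15β-Me, 14α-OAc, 10α-H) | C1C=C[C@H](OC(C)=O)[C@](C)([C@@H](OC(C)=O)C=C)[C@H]1COC(C)=O | intermediate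
6 | enone: 5 with C11 ketone conjugated to C12=C13 | O=C1C=C[C@H](OC(C)=O)[C@](C)([C@@H](OC(C)=O)C=C)[C@H]1COC(C)=O | intermediate
7 | ketone: 12,13-dihydro 6 | O=C1CC[C@H](OC(C)=O)[C@](C)([C@@H](OC(C)=O)C=C)[C@H]1COC(C)=O | intermediate
8 | exo-methylene triacetate: 7 with C11=CH2 | C=C1CC[C@H](OC(C)=O)[C@](C)([C@@H](OC(C)=O)C=C)[C@H]1COC(C)=O | intermediate
9 | primary alcohol: 8 with free C9–OH | C=C1CC[C@H](OC(C)=O)[C@](C)([C@@H](OC(C)=O)C=C)[C@H]1CO | intermediate
10 | C9 aldehyde: 9 oxidised at C9 (10α-H) | C=C1CC[C@H](OC(C)=O)[C@](C)([C@@H](OC(C)=O)C=C)[C@H]1C=O | intermediate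
11 | methyl propionate | CCC(=O)OC | starting material
12 | methyl dimethoxyacetate | COC(OC)C(=O)OC | starting material
13 | methyl 4,4-dimethoxy-2-methyl-3-oxobutanoate (racemic, enolisable) | COC(OC)C(=O)C(C)C(=O)OC | intermediate
14 | methyl (Z)-4,4-dimethoxy-2-methyl-3-(trifluoromethylsulfonyloxy)but-2-enoate | COC(OC)/C(OS(=O)(=O)C(F)(F)F)=C(\C)C(=O)OC | intermediate
15 | (9S)-hydroxy ester: C9 carbinol bearing the (E)-C8(CH(OMe)2)=C17(Me)CO2Me unit, C9 cis to CO2Me | C=C1CC[C@H](OC(C)=O)[C@](C)([C@@H](OC(C)=O)C=C)[C@H]1[C@H](O)/C(C(OC)OC)=C(/C)C(=O)OC | intermediate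
16 | (9S)-isobutenolide: 4-(dimethoxymethyl)-3-methylfuran-2(5H)-one carrying ring A at C5 (O9–C19 lactone) | C=C1CC[C@H](OC(C)=O)[C@](C)([C@@H](OC(C)=O)C=C)[C@H]1[C@@H]2OC(=O)C(C)=C2C(OC)OC | intermediate
17 | 8,17-epoxy isolactone: epoxide oxygen trans to ring A on the lactone ring | C=C1CC[C@H](OC(C)=O)[C@](C)([C@@H](OC(C)=O)C=C)[C@H]1[C@@H]2OC(=O)[C@@]3(C)O[C@@]23C(OC)OC | intermediate
18 | 8-hydroxy isolactone acetal: 8-OH trans to ring A, 17-Me cis to the C7 acetal | C=C1CC[C@H](OC(C)=O)[C@](C)([C@@H](OC(C)=O)C=C)[C@H]1[C@@H]2OC(=O)[C@H](C)[C@]2(O)C(OC)OC | intermediate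
19 | alpha-hydroxy aldehyde: 18 with C7 as CHO | C=C1CC[C@H](OC(C)=O)[C@](C)([C@@H](OC(C)=O)C=C)[C@H]1[C@@H]2OC(=O)[C@H](C)[C@]2(O)C=O | intermediate
20 | prop-2-yn-1-ol | C#CCO | starting material
21 | (Z)-2-(chloromethylidene)but-3-en-1-ol | OC/C(C=C)=C\Cl | intermediate
22 | (Z)-2-(bromomethyl)-1-chlorobuta-1,3-diene | BrC/C(C=C)=C\Cl | intermediate
23 | isolactone chlorohydrin: (6S,7R) anti-chlorohydrin with C5=C16 methylene and C4 vinyl, lactone still on O9 | C=C1CC[C@H](OC(C)=O)[C@](C)([C@@H](OC(C)=O)C=C)[C@H]1[C@@H]2OC(=O)[C@H](C)[C@]2(O)[C@@H](O)[C@@H](Cl)C(=C)C=C | intermediate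
24 | 9-hydroxy seco-triene lactone: C7–O–C19 γ-lactone, free 9-OH and 8-OH, (6S,7R,8R,9S,17R) | C=C1CC[C@H](OC(C)=O)[C@](C)([C@@H](OC(C)=O)C=C)[C@H]1[C@H](O)[C@]2(O)[C@@H](C)C(=O)O[C@H]2[C@@H](Cl)C(=C)C=C | intermediate
25 | seco-triene triacetate: 9-O-acetyl 24 | C=C1CC[C@H](OC(C)=O)[C@](C)([C@@H](OC(C)=O)C=C)[C@H]1[C@H](OC(C)=O)[C@]2(O)[C@@H](C)C(=O)O[C@H]2[C@@H](Cl)C(=C)C=C | intermediate
26 | CNP0178742.1, (1R,2S,3Z,6S,7R,8R,9S,10S,14S,17R)-2,9,14-triacetoxy-6-chloro-8-hydroxybriara-3,5(16),11(20)-trien-19,7-olide | C=C1CC[C@H](OC(C)=O)[C@]2(C)[C@@H](OC(C)=O)/C=C\C(=C)[C@H](Cl)[C@@H]3OC(=O)[C@H](C)[C@@]3(O)[C@@H](OC(C)=O)[C@@H]12 | target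

**Totals and risks**
Total steps: 19. Longest linear sequence: 15 steps (1–8, 11–14, 17–19).

Most likely to fail:

Step 17 (the new chloroallylation). The allylchromium species may react at its α-carbon, the allylic chloride product may be reduced further by divalent chromium, or a chelated transition state may give the C7 epimer. Fallback with known chemistry, setting out from 19: zirconium-catalysed carboalumination of but-1-en-3-yne followed by iodine gives (E)-1-iodo-2-methylbuta-1,3-diene F1. Nozaki–Hiyama–Kishi coupling of F1 with 19 (CrCl2, NiCl2 cat., DMF) gives the Felkin dienyl carbinol F2. Selenium-catalysed ene-type allylic chlorination of F2 (PhSeCl 10 mol %, N-chlorosuccinimide, CH2Cl2) places chlorine on C6 and moves the double bond to C5=C16, giving chlorohydrin 23 after separation of C6 epimers. The acid treatment of step 17 then brings the route back at 24.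

Step 19 (ten-membered ring closure). Strain, oligomerisation or attack on the diene may defeat the metathesis of 25. Fallback, setting out from 23 (isolated by leaving out the acid treatment of step 17): metathesis is run on this cis-fused isolactone, where both alkene-bearing arms sit on the same face of the five-membered ring and 7-OH and 8-OH are free, to give the macrocyclic isolactone F3. Acid-promoted lactone transfer to O7 inside the macrocycle gives the 9-hydroxy macrocycle F4, and acetylation (Ac2O, DMAP) comes back to the route at 26.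

Step 12 (epoxidation of the tetrasubstituted butenolide). Conjugate addition to the fully substituted C8 may be too slow, or C9 may epimerise. Fallback, setting out from 16: copper-catalysed conjugate borylation (CuCl, N-heterocyclic carbene ligand, NaOt-Bu, B2pin2, MeOH, THF) adds boron to C8 trans to ring A and gives the tertiary pinacol boronate F5. Oxidation with NaBO3 (retention at C8) comes back at 18, bypassing 17 and the SmI2 step.

**Further compounds**
F1 | step 17 | (E)-1-iodo-2-methylbuta-1,3-diene | I/C=C(\C)C=C
F2 | step 17 | dienyl carbinol: (7S)-carbinol of 19 carrying the (E)-CH=C(CH3)CH=CH2 group, lactone on O9 | C=C1CC[C@H](OC(C)=O)[C@](C)([C@@H](OC(C)=O)C=C)[C@H]1[C@@H]2OC(=O)[C@H](C)[C@]2(O)[C@@H](O)/C=C(\C)C=C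
F3 | step 19 | macrocyclic isolactone: (3Z) ten-membered ring closed, O9–C19 lactone, free 7-OH and 8-OH | C=C1CC[C@H](OC(C)=O)[C@]2(C)[C@@H](OC(C)=O)/C=C\C(=C)[C@H](Cl)[C@H](O)[C@@]3(O)[C@@H](C)C(=O)O[C@H]3[C@@H]12
F4 | step 19 | 9-hydroxy macrocycle: 9-O-deacetyl 26 | C=C1CC[C@H](OC(C)=O)[C@]2(C)[C@@H](OC(C)=O)/C=C\C(=C)[C@H](Cl)[C@@H]3OC(=O)[C@H](C)[C@@]3(O)[C@@H](O)[C@@H]12
F5 | step 12 | tertiary pinacol boronate: 18 with Bpin in place of 8-OH | C=C1CC[C@H](OC(C)=O)[C@](C)([C@@H](OC(C)=O)C=C)[C@H]1[C@@H]2OC(=O)[C@H](C)[C@]2(B3OC(C)(C)C(C)(C)O3)C(OC)OC
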